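(Readings and results are calculated for an exercise.)

As the chemist on this flask, I had two earlier runs at other loadings of pre-initiator.

common to all: free monomer 0.14 M
- amber: pre-initiator 4.4 mol%; run made earlier
- red: pre-initiator 18 mol%; run made earlier
- flask: pre-initiator 8.8 mol%; time 12 min

| run | time / min | monomer in chains / % | free monomer / % |
|---|---|---|---|
| amber | 4.00 | 11 | 88 |
| amber | 8.00 | 16 | 84 |
| amber | 10.0 | 15 | 86 |
| amber | 15.0 | 21 | 84 |
| red | 4.00 | 28 | 74 |
| red | 8.00 | 31 | 67 |
| red | 10.0 | 35 | 67 |
| red | 15.0 | 34 | 63 |

(scatter of a reading: 1.5 percentage points)

* average number of monomer units in a chain (chains begun, living or dead) at 12 min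
* part of the free monomer that has reacted at 12 min

- the average divides the monomer in chains by the number of chains begun, living and dead together
- the earlier runs do not show the number of chains; that part of a forecast is a guess

Both runs slowed: their last 3 readings of monomer in chains averaged 17.3% in amber and 33.3% in red, each with the scatter of its readings. The flask's loading is twice amber's and red's is twice the flask's, so I took the geometric mean of those averages, 24.0%. For chain length I used the feed ratio, free monomer charged per pre-initiator charged, 11.4, the usual target degree of polymerisation. If each pre-initiator begins one chain, the reacted part times this ratio is the average chain, here 2.73 units, which is a guess because the earlier runs show no chain count.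

The forecast gave 24% and 2.8 units, slightly longer than my chain, and held that “the active species is dying or the pre-initiator is used up”.

The flask gave 23.4% and 2.66 units per chain.

    free monomer + initiator → living end + monomer in chains (k = 15.0 M⁻¹ min⁻¹)
    free monomer + living end → monomer in chains + living end, rate k2*[living end]*[free monomer] (k = 8.50 M⁻¹ min⁻¹)
    monomer in chains + living end → free monomer + living end, rate k3*[living end] as long as [monomer in chains] is above zero (k = 0.400 min⁻¹)
    2 living end → dead end (k = 42.0 M⁻¹ min⁻¹)
    pre-initiator → initiator (k = 1.90 min⁻¹)

In the flask, the half-life of pre-initiator by its own step, 0.36 min, was far shorter than the 12 min of the run; at 12.0 min pre-initiator stood at 0% of its charge and initiator at 1.80 × 10⁻¹⁰ M, and the reacted part times the feed ratio gives 2.66 against 2.66. The same flask read at 3.0 min, with 0.33% of its pre-initiator left and initiator at 2.54 × 10⁻⁴ M, had 15.8% reacted, and the feed ratio gives 1.79 against 1.84.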